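**Retrosynthetic overview**
- Target ⇐ anti hydrolysis of an 8α,9α-epoxide ⇐ carbonylative esterification of the C6 alcohol with a protected 4-bromophenol and CO.
- C5–H and C6–OH ⇐ syn hydroboration of C5=C6; C4 carbinol ⇐ isopropyl addition to the cyclopentanone; epoxide ⇐ C8=C9. All three reagents are planned to attack anti to the angular methyl.
- Seven-membered ring ⇐ ring-closing metathesis of an (E)-alkylidenecyclopentanone carrying allyl and methallyl-type arms.
- Five-membered ring ⇐ gold-catalysed ring expansion (1,2-alkyl shift) of a 1-alkynylcyclobutanol built from an α-quaternary cyclobutanone and a skipped enyne.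
- The only catalyst-set stereocentre (C1) ⇐ asymmetric α-allylation of 2-methylcyclobutanone; ring order: four (bought) → five → seven.

Assumption: positions are given in daucane numbering (C1 = ring-fusion C–CH3, C4 = isopropyl carbinol, C5 = ring-fusion CH, C6 = ester carbon, C8/C9 = diol carbons), and 2-(4-bromophenoxy)oxane is bought as the protected form of 4-bromophenol.

**Step 1**
Reactants: 1 2-methylcyclobutan-1-one (racemic); 2 prop-2-en-1-ol
Product: 3 (2R)-2-methyl-2-(prop-2-en-1-yl)cyclobutan-1-one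
Conditions: Pd2(dba)3 (2.5 mol%), tBuXPhos (11 mol%), H8-TRIP (10 mol%, enantiomer giving the (2R) product), CO2 (1 atm), 5 Å MS, cyclohexane, 50 °C
Reagents that add atoms: none
Why: Proposed new method: the chiral phosphoric acid both enolises racemic 1 to its achiral, more substituted enol and serves as counter-anion of the allyl–palladium cation generated from allyl alcohol by zerovalent palladium, so C–C bond formation inside this hydrogen-bonded chiral ion pair sets the quaternary stereocentre (R) from both enantiomers of 1; the closest known reaction type is the direct Tsuji–Trost α-allylation of α-branched five- to seven-membered ketones with allyl alcohol under palladium/chiral phosphoric acid catalysis, which has not been shown for cyclobutanones.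

**Step 2**
Reactants: 4 3-chloro-2-methylprop-1-ene; 5 ethynylmagnesium bromide
Product: 6 2-methylpent-1-en-4-yne
Conditions: CuCl (5 mol%), THF, 0 → 50 °C
Reagents that add atoms: none
Why: Copper-catalysed allylic substitution of the chloride by the alkynyl Grignard reagent gives the skipped enyne; no stereocentre is formed.

**Step 3**
Reactants: 6 2-methylpent-1-en-4-yne; 3 (2R)-2-methyl-2-(prop-2-en-1-yl)cyclobutan-1-one
Product: 8 (2R)-2-methyl-1-(4-methylpent-4-en-1-yn-1-yl)-2-(prop-2-en-1-yl)cyclobutan-1-ol (both carbinol epimers), via lithium acetylide 7 (not isolated)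
Conditions: n-BuLi, THF, −78 °C; then 3, −78 → 0 °C; aq. NH4Cl
Reagents that add atoms: none
Why: Nucleophilic 1,2-addition of the lithium acetylide to the strained, very electrophilic cyclobutanone; the carbinol centre forms as a mixture, which does not matter because it becomes the carbonyl carbon in step 4, and the quaternary centre is untouched.

**Step 4**
Reactants: 8 (2R)-2-methyl-1-(4-methylpent-4-en-1-yn-1-yl)-2-(prop-2-en-1-yl)cyclobutan-1-ol
Product: 9 (2E,3R)-3-methyl-2-(3-methylbut-3-en-1-ylidene)-3-(prop-2-en-1-yl)cyclopentan-1-one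
Conditions: (4-CF3C6H4)3PAuCl (2 mol%), AgSbF6 (2 mol%), CH2Cl2, 0 °C → rt
Reagents that add atoms: none
Why: Gold-catalysed ring expansion of a 1-alkynylcyclobutanol (semipinacol-type 1,2-alkyl shift, not pericyclic): the cationic monovalent gold–alkyne complex is attacked anti by the migrating ring bond, the more substituted (quaternary) carbon migrates with retention so the four-ring becomes the cyclopentanone, and protodeauration leaves only the (E)-alkylidene isomer, in which C7 and C1 are cis as the seven-ring closure requires.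

**Step 5**
Reactants: 9 (2E,3R)-3-methyl-2-(3-methylbut-3-en-1-ylidene)-3-(prop-2-en-1-yl)cyclopentan-1-one
Product: 10 (3aR)-3a,6-dimethyl-3,3a,4,7-tetrahydroazulen-1(2H)-one
Conditions: second-generation Hoveyda–Grubbs catalyst (5 mol%), 1,4-benzoquinone (10 mol%), CH2Cl2 (5 mM), 40 °C
Reagents that add atoms: none
Why: Ring-closing metathesis between the allyl group and the 1,1-disubstituted alkene forms the seven-membered ring and the trisubstituted C8=C9 bond with loss of ethene; the conjugated C5=C6 bond does not take part and no stereocentre changes.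

**Step 6**
Reactants: 10 (3aR)-3a,6-dimethyl-3,3a,4,7-tetrahydroazulen-1(2H)-one
Product: 11 (3aR,5S,6R)-5,6-epoxy-3a,6-dimethyl-3,3a,4,5,6,7-hexahydroazulen-1(2H)-one (8α,9α-epoxide)
Conditions: mCPBA (1.05 equiv), NaHCO3, CH2Cl2, −20 → 0 °C
Reagents that add atoms: mCPBA (3-chloroperoxybenzoic acid), OOC(=O)c1cccc(Cl)c1
Why: Prilezhaev epoxidation is chemoselective for the electron-rich trisubstituted C8=C9 bond over the enone double bond and is expected on the α-face, opposite the pseudo-axial angular methyl, giving the 8α,9α-epoxide that masks this alkene for step 8 and is the precursor of the diol.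

**Step 7**
Reactants: 11 (3aR,5S,6R)-5,6-epoxy-3a,6-dimethyl-3,3a,4,5,6,7-hexahydroazulen-1(2H)-one
Product: 12 (1R,3aR,5S,6R)-5,6-epoxy-3a,6-dimethyl-1-(propan-2-yl)-1,2,3,3a,4,5,6,7-octahydroazulen-1-ol
Conditions: iPrMgCl, CeCl3 (anhydrous, 1.5 equiv), THF, −78 °C
Reagents that add atoms: isopropylmagnesium chloride, CC(C)[Mg]Cl
Why: The weakly basic organocerium reagent adds 1,2 to the conjugated ketone without enolisation or epoxide opening, and approach from the α-face opposite the angular methyl sets C4 with hydroxyl β and isopropyl α.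

**Step 8**
Reactants: 12 (1R,3aR,5S,6R)-5,6-epoxy-3a,6-dimethyl-1-(propan-2-yl)-1,2,3,3a,4,5,6,7-octahydroazulen-1-ol
Product: 14 (1R,3aR,5S,6R,8S,8aS)-5,6-epoxy-3a,6-dimethyl-1-(propan-2-yl)decahydroazulene-1,8-diol, via alkylborane 13 (not isolated)
Conditions: BH3·THF (4 equiv), THF, 0 °C → rt; then 3 M NaOH, 30% H2O2, 0 °C
Reagents that add atoms: hydrogen peroxide, OO
Why: Hydroboration–oxidation: borane adds syn and anti-Markovnikov to the trisubstituted C5=C6 bond from the α-face (opposite the angular methyl and the allylic C4–O bond), so H5 and the C6 hydroxyl both end up α, which fixes the trans ring fusion and the C6 carbinol in one step, and C–B oxidation proceeds with retention.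

**Step 9**
Reactants: 14 (1R,3aR,5S,6R,8S,8aS)-5,6-epoxy-3a,6-dimethyl-1-(propan-2-yl)decahydroazulene-1,8-diol; 15 2-(4-bromophenoxy)oxane (racemic)
Product: 16 [(1R,3aR,5S,6R,8S,8aS)-5,6-epoxy-1-hydroxy-3a,6-dimethyl-1-(propan-2-yl)decahydroazulen-8-yl] 4-(oxan-2-yloxy)benzoate (both acetal epimers)
Conditions: 15 (1.5 equiv), Pd(OAc)2 (5 mol%), Xantphos (10 mol%), CO (1 atm), Et3N, DMAP (20 mol%), toluene, 80 °C
Reagents that add atoms: carbon monoxide, [C-]#[O+]
Why: Palladium-catalysed alkoxycarbonylation (Heck carbonylation): oxidative addition of 15, CO insertion and acyl transfer to the only secondary hydroxyl (the tertiary C4 hydroxyl is too hindered) give the benzoate with retention at C6, the epoxide being inert to these basic conditions.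

**Step 10**
Reactants: 16 [(1R,3aR,5S,6R,8S,8aS)-5,6-epoxy-1-hydroxy-3a,6-dimethyl-1-(propan-2-yl)decahydroazulen-8-yl] 4-(oxan-2-yloxy)benzoate
Product: 18 [(1R,3aR,5S,6S,8S,8aS)-1,5,6-trihydroxy-3a,6-dimethyl-1-(propan-2-yl)decahydroazulen-8-yl] 4-hydroxybenzoate (target; daucane 1R,4R,5S,6S,8S,9S), via phenol epoxide 17 (not isolated)
Conditions: HClO4 (0.5 M aq., catalytic), THF/H2O 3:1, 0 °C → rt
Reagents that add atoms: water, O
Why: Acid-catalysed epoxide hydrolysis: water attacks the tertiary C8 anti to the epoxide oxygen (inversion at C8, retention at C9), turning the 8α,9α-epoxide into the 8β,9α-diol (8S,9S), while the same dilute acid cleaves the acetal protecting group.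

**Compound list**
1 | 2-methylcyclobutan-1-one (racemic) | CC1CCC1=O | starting material
2 | prop-2-en-1-ol | C=CCO | starting material
3 | (2R)-2-methyl-2-(prop-2-en-1-yl)cyclobutan-1-one | C[C@]1(CC=C)CCC1=O | intermediate
4 | 3-chloro-2-methylprop-1-ene | CC(=C)CCl | starting material
5 | ethynylmagnesium bromide | C#C[Mg]Br | starting material
6 | 2-methylpent-1-en-4-yne | CC(=C)CC#C | intermediate
7 | lithium 4-methylpent-4-en-1-yn-1-ide (lithium acetylide) | [Li]C#CCC(C)=C | intermediate
8 | (2R)-2-methyl-1-(4-methylpent-4-en-1-yn-1-yl)-2-(prop-2-en-1-yl)cyclobutan-1-ol (both carbinol epimers) | C=CC[C@@]1(C)CCC1(O)C#CCC(C)=C | intermediate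
9 | (2E,3R)-3-methyl-2-(3-methylbut-3-en-1-ylidene)-3-(prop-2-en-1-yl)cyclopentan-1-one | O=C1CC[C@](C)(CC=C)/C1=C\CC(C)=C | intermediate
10 | (3aR)-3a,6-dimethyl-3,3a,4,7-tetrahydroazulen-1(2H)-one | O=C1CC[C@]2(C)CC=C(C)CC=C12 | intermediate
11 | (3aR,5S,6R)-5,6-epoxy-3a,6-dimethyl-3,3a,4,5,6,7-hexahydroazulen-1(2H)-one | O=C1CC[C@]2(C)C[C@@H]3O[C@]3(C)CC=C12 | intermediate
12 | (1R,3aR,5S,6R)-5,6-epoxy-3a,6-dimethyl-1-(propan-2-yl)-1,2,3,3a,4,5,6,7-octahydroazulen-1-ol | CC(C)[C@]1(O)CC[C@]2(C)C[C@@H]3O[C@]3(C)CC=C12 | intermediate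
13 | alkylborane: C6-boryl, O4-boryl adduct of 12 (boron α at C6, H α at C5) | CC(C)[C@]1(OB)CC[C@]2(C)C[C@@H]3O[C@]3(C)C[C@H](B)[C@H]21 | intermediate
14 | (1R,3aR,5S,6R,8S,8aS)-5,6-epoxy-3a,6-dimethyl-1-(propan-2-yl)decahydroazulene-1,8-diol (8α,9α-epoxy-8,9-dihydrojaeschkeanadiol) | CC(C)[C@]1(O)CC[C@]2(C)C[C@@H]3O[C@]3(C)C[C@H](O)[C@H]21 | intermediate
15 | 2-(4-bromophenoxy)oxane (racemic; tetrahydropyranyl ether of 4-bromophenol) | Brc1ccc(OC2CCCCO2)cc1 | starting material
16 | [(1R,3aR,5S,6R,8S,8aS)-5,6-epoxy-1-hydroxy-3a,6-dimethyl-1-(propan-2-yl)decahydroazulen-8-yl] 4-(oxan-2-yloxy)benzoate | CC(C)[C@]1(O)CC[C@]2(C)C[C@@H]3O[C@]3(C)C[C@H](OC(=O)c4ccc(OC5CCCCO5)cc4)[C@H]21 | intermediate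
17 | [(1R,3aR,5S,6R,8S,8aS)-5,6-epoxy-1-hydroxy-3a,6-dimethyl-1-(propan-2-yl)decahydroazulen-8-yl] 4-hydroxybenzoate (phenol epoxide) | CC(C)[C@]1(O)CC[C@]2(C)C[C@@H]3O[C@]3(C)C[C@H](OC(=O)c4ccc(O)cc4)[C@H]21 | intermediate
18 | [(1R,3aR,5S,6S,8S,8aS)-1,5,6-trihydroxy-3a,6-dimethyl-1-(propan-2-yl)decahydroazulen-8-yl] 4-hydroxybenzoate | CC(C)[C@]1(O)CC[C@]2(C)C[C@H](O)[C@@](C)(O)C[C@H](OC(=O)c3ccc(O)cc3)[C@H]21 | target

**Step count**
Total steps: 10. Longest linear sequence: 9 (steps 1, 3, 4, 5, 6, 7, 8, 9, 10; step 2 is a one-step branch).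

**Steps most likely to fail**

Step 1 (the proposed new allylation). Enolisation of the strained ketone may be slow, or the ring may open. The fallback is the known decarboxylative asymmetric allylic alkylation of cyclobutanone β-keto esters. It sets out from allyl alcohol 2, which with 1,1'-carbonyldiimidazole gives prop-2-en-1-yl 1H-imidazole-1-carboxylate F1. Commercial cyclobutanone F2 (five heavy atoms) is C-acylated with F1 (LiN(SiMe3)2, THF, −78 °C) to prop-2-en-1-yl 2-oxocyclobutane-1-carboxylate F3. Methylation (MeI, K2CO3, acetone) gives prop-2-en-1-yl 1-methyl-2-oxocyclobutane-1-carboxylate F4. Pd2(dba)3 with an electron-poor tert-butyl phosphinooxazoline ligand of the handedness that gives the (2R) ketone then converts F4 with loss of CO2 and comes back to the route at 3.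

Step 4 (gold ring expansion). The substrate is also a 1,6-enyne, so gold-catalysed enyne cycloisomerisation may compete with the 1,2-shift, and the skipped diene of 9 can move into conjugation. The fallback sets out from 8 and replaces π-acid catalysis by an epoxide semipinacol shift. Trans-reduction with NaAlH2(OCH2CH2OMe)2 gives (2R)-2-methyl-1-[(1E)-4-methylpenta-1,4-dien-1-yl]-2-(prop-2-en-1-yl)cyclobutan-1-ol F5. Hydroxyl-directed epoxidation (VO(acac)2, tBuOOH), which touches only the allylic alkene, gives the epoxy alcohol (2R)-2-methyl-1-[3-(2-methylprop-2-en-1-yl)oxiran-2-yl]-2-(prop-2-en-1-yl)cyclobutan-1-ol F6. BF3·OEt2 at −78 °C triggers the 1,2-shift of the quaternary carbon to (3R)-2-(1-hydroxy-3-methylbut-3-en-1-yl)-3-methyl-3-(prop-2-en-1-yl)cyclopentan-1-one F7. Dehydration (MsCl, Et3N, then DBU) erases the new carbinol centres, so all diastereomers converge, and the sequence comes back at 9.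

Step 8 (hydroboration). α-Face selectivity rests on the angular methyl alone and is opposed by the α-isopropyl group, and borane may slowly reduce the epoxide. The same facial argument carries steps 6 and 7, so their selectivity is also unproven. The fallback sets out from 11 and sets C6 and C5 before C4. Copper-catalysed conjugate borylation (CuCl, NaOtBu, a chiral ferrocenyl bisphosphine, B2pin2, MeOH) gives the β-boryl ketone (3aR,5S,6R,8S,8aR)-5,6-epoxy-3a,6-dimethyl-8-(4,4,5,5-tetramethyl-1,3,2-dioxaborolan-2-yl)octahydroazulen-1(2H)-one F8; the ligand controls C6, but C5 is set by enolate protonation and stays epimerisable, which is the weak point of this fallback. Oxidation with NaBO3·4H2O gives the β-hydroxy ketone (3aR,5S,6R,8S,8aS)-5,6-epoxy-8-hydroxy-3a,6-dimethyloctahydroazulen-1(2H)-one F9. iPrMgCl/CeCl3 then adds anti to the C5–C6 bond (1,2-induction with chelation), and the sequence comes back at 14.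

**Further compounds**
F1 | step 1 | prop-2-en-1-yl 1H-imidazole-1-carboxylate | C=CCOC(=O)n1ccnc1
F2 | step 1 | cyclobutanone | O=C1CCC1
F3 | step 1 | prop-2-en-1-yl 2-oxocyclobutane-1-carboxylate | C=CCOC(=O)C1CCC1=O
F4 | step 1 | prop-2-en-1-yl 1-methyl-2-oxocyclobutane-1-carboxylate | C=CCOC(=O)C1(C)CCC1=O
F5 | step 4 | (2R)-2-methyl-1-[(1E)-4-methylpenta-1,4-dien-1-yl]-2-(prop-2-en-1-yl)cyclobutan-1-ol | C=CC[C@@]1(C)CCC1(O)/C=C/CC(C)=C
F6 | step 4 | (2R)-2-methyl-1-[3-(2-methylprop-2-en-1-yl)oxiran-2-yl]-2-(prop-2-en-1-yl)cyclobutan-1-ol | C=CC[C@@]1(C)CCC1(O)C2OC2CC(C)=C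
F7 | step 4 | (3R)-2-(1-hydroxy-3-methylbut-3-en-1-yl)-3-methyl-3-(prop-2-en-1-yl)cyclopentan-1-one | O=C1CC[C@](C)(CC=C)C1C(O)CC(C)=C
F8 | step 8 | (3aR,5S,6R,8S,8aR)-5,6-epoxy-3a,6-dimethyl-8-(4,4,5,5-tetramethyl-1,3,2-dioxaborolan-2-yl)octahydroazulen-1(2H)-one | O=C1CC[C@]2(C)C[C@@H]3O[C@]3(C)C[C@H](B4OC(C)(C)C(C)(C)O4)[C@@H]12
F9 | step 8 | (3aR,5S,6R,8S,8aS)-5,6-epoxy-8-hydroxy-3a,6-dimethyloctahydroazulen-1(2H)-one | O=C1CC[C@]2(C)C[C@@H]3O[C@]3(C)C[C@H](O)[C@@H]12
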